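##### Structural features

Ficucaricone C is a 2,2-dimethyl-2H-chromene: benzene ring A is fused through C4a and C8a to a pyran that holds O1, the quaternary C2 and the C3=C4 alkene. C6 of ring A bears a 1,2-diketone, Ca(=O)–Cb(=O), whose far end is ring B, a para-disubstituted benzene carrying a prenyl ether. Ring A is substituted at five of its six carbons (C5 OMe, C6 acyl, C7 OH, C8a the pyran oxygen, C4a the vinyl carbon C4); only C8 keeps a hydrogen. There is no stereocentre, so no two stereocentres are adjacent, and the only geometric element is the ring alkene, which is cis by necessity. The fragile parts are: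
- the diketone: hydroxide and alkoxides add to it and can start a benzilic rearrangement, and the C7 hydroxyl can close onto Cb as a hemiketal;
- the prenyl aryl ether: acid, zerovalent palladium, quinone oxidants;
- the electron-rich chromene alkene: acid, electrophilic oxidants;
- the C5 methoxy group beside a carbonyl: Lewis acids.

The real difficulty is regiochemical: three different oxygen functions sit in a 1,3,5 pattern on ring A, each carbon substituent lies between two of them, and the C6 carbonyl carbon is shielded on both sides. The key step exploits the fact that O1 on C8a is para, and O7 on C7 ortho, to the carbonyl carbon on C6. If both oxygens are written as fluorines, ring A gains a mirror plane through C5 and C8, and a C6 ester then activates the C8a fluoride for displacement by an alkoxide tethered at C4a.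

##### Logic of the disconnections

**22 to 21.** The Cb carbonyl is traced back to a 1,3-dithiane, so the two C–S bonds of 21 stand for the C=O bond. The diketone is the least robust function and should appear last, after every strongly basic step. 21 is a plain, hindered monoketone. The forward step must open the thioketal without touching two alkenes, a free phenol and an electron-rich arene; this calls for alkylative hydrolysis near neutral pH and not for a halogen or heavy-metal oxidant.

**21 to 19.** The C7–O bond is cut and the hydroxyl is replaced by fluorine. Fluorine is used as a stand-in for O7 that needs no protecting group: it is inert to the carbanion chemistry of the preceding step and it is small. The gain is that a protection and a deprotection are saved. The demand is an SNAr at a fluoride ortho to a ketone that its neighbours twist out of the ring plane. The oxygen nucleophile must deliver OH directly and must not attack the ketone.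

**19 to 14 and 17.** The Ca–Cb bond is cut between an ester (Ca at the acid level) and an acyl anion equivalent of ring B (18, made from 17 in the flask). It is the most convergent cut: two halves of similar size and no redox adjustment. The bond is made while C7 still carries fluorine and not oxygen, so that the ester of 14 has one small ortho neighbour, is more electrophilic and has no acidic OH beside it. The demand is addition of a tertiary, sulfur-stabilised carbanion to a shielded ester without substitution at the ortho fluoride.

**17 to 16 to 15.** The prenyl O–C bond and the two C–S bonds are cut. 15 already holds Cb at the aldehyde level, so ring B needs no halogen–metal exchange and no formylation. The thioacetal is made before the ether, so that Lewis acid and thiol never meet the acid-labile prenyl group.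

**14 to 11.** The O1–C8a bond is cut. This opens the pyran ring to a tertiary Z-allylic alcohol on C4a and a fluoride on C8a, para to the ester. Ring A of 11 is then a simple arene whose whole pattern is set by lithiation. The forward step needs the alkoxide to attack one carbon only. The tether can reach two ring carbons, C8a (bearing F) and C5 (bearing OMe); the fluorine-bearing carbon should react far faster. The fluoride ortho to the ester is out of reach, so it can only be attacked intermolecularly. A non-nucleophilic amide base at high dilution is therefore preferred to an alkoxide base, which could itself substitute an activated fluoride.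

**11 to 10.** The Z alkene is traced to an alkyne. Syn addition of hydrogen on a poisoned surface sets the one geometry that lets the oxygen reach C8a, so no olefination selectivity is involved.

**10 to 8 and 9.** The C4a–C4 bond (sp2–sp) is cut. 9 brings C4, C3, C2, both methyl groups and O1 in one piece. The coupling must work at an iodide flanked by OMe and F, and the base must be a tertiary amine so that no amine displaces an activated fluoride.

**8 to 7 to 5 to 3 to 1.** In turn, the bonds cut are the C8–Si bond of a temporary block, the C6–Ca bond, the C4a–I bond and the C–Si bond.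
- In 1 the most acidic hydrogen lies between the fluorines (the future C8), so this site is silylated first.
- The two hydrogens left are then equivalent, each between OMe and F, and two successive lithiations place iodine and ester with no regiochemical choice.
- Iodine goes in before the ester and the third metalation uses a lithium amide, so that no alkyllithium meets a C–I bond or an ester.
- All three metalations must stay at −78 °C, because aryllithiums ortho to fluorine lose LiF on warming.

##### Other disconnections considered

**Alternative 1:** The cut removes both bonds to Cb (Ca–Cb and Cb–C1' of ring B) and supplies Cb as an isocyanide carbon.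
- Forward step: aryllithium A4 would add to the hindered isocyanide A3 to give the lithiated imine A5, an sp2 acyl anion equivalent. A5 would open the benzodioxinone A2 at its carbonyl; the acetal carbon leaves as a ketone and O7 is freed as the phenoxide, giving the mono-imine A1. Mild aqueous acid would then hydrolyse A1 to 22.
- In favour: both bonds to Cb form in one flask. The nucleophile is much smaller than the tertiary carbanion 18. The electrophile is an activated cyclic ester that frees O7 in the same event, so there is no protecting group, no sulfur and no separate hydroxylation.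
- Against: α-addition of an aryllithium to an isocyanide is less dependable than that of an alkyllithium, and A5 can take up a second isocyanide. More seriously, A2 presupposes the 7-hydroxy-6-carboxylic acid of the chromene, so the ring A regiochemistry is moved upstream and not solved. Making A2 from 14 would take about three more steps, one in strong acid that the chromene alkene tolerates poorly.
- Comparison: for the diketone assembly itself, alternative 1 is the better plan (smaller nucleophile, activated acyl donor, mild unmasking). On the structure of ring A the chosen plan is stronger. In step count the two come out about equal once A2 has to be prepared.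

**Alternative 2:** The cut opens ring A at C4a–C5 and C6–C7.
- Forward step: a Diels–Alder reaction of the bis(silyloxy)diene A7 with the methoxy ynone A8, then aromatisation by loss of the C7 methoxy group and desilylation, would give A6. A6 would still need oxidative closure of the prenyl group onto the C8a hydroxyl and hydrolysis of the dimethyl ketal.
- In favour: ring A is built from acyclic parts with all five substituents placed by the polarity of the partners (nucleophilic diene terminus C4a to the β-carbon C5 of the ynone). Ca and Cb are present from the start, so no hindered acylation is needed.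
- Against: A8 is a push–pull alkyne, a weak dienophile that hydrates easily. A7 is substituted at its nucleophilic terminus, so it is slower and hydrolytically labile. Aromatisation must expel the methoxy group and not a silyloxy group. The later chromene closure needs a quinone oxidant, which also attacks prenyl aryl ethers, and the ketal hydrolysis needs acid, which the chromene and the prenyl ether dislike.
- Comparison: on regiocontrol of ring A it is the equal of the chosen plan, and in convergence it is better. Mechanistically its cycloaddition is less secure than an SNAr closure. With three to five steps for each of A7 and A8, no step is saved.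

**Alternative 3:** The cut is again Ca–Cb, but the bond is made intramolecularly from a ring B benzyl ether on O7.
- Forward step: A10 could be made from 14 and the benzylic alcohol A11 by SNAr. A hindered lithium amide would deprotonate the OCH2 group, and the carbanion would attack the neighbouring ester in a Dieckmann-type closure to the benzofuranone A9. Hydroxylation of A9 at its C2 would give the hemiketal A12, the ring tautomer of 22.
- In favour: it is compatible with the chosen key step, since it starts from 14. The alcohol A11 serves as hydroxide surrogate and as carbon nucleophile at once. The C–C bond forms by a 5-exo-trig attack, which overcomes the shielding of the ester far better than the intermolecular attack of 18. No protecting group and no thioketal are needed.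
- Against: the α-oxy benzyl carbanion can undergo a [1,2]-Wittig rearrangement. The prenyl OCH2 of ring B is an allylic ether of similar acidity and invites the same rearrangement. A9 is more acidic than A10 and consumes base. The last step is an oxidation that must spare two alkenes, and A12 must then open to the diketone.
- Comparison: in step count it equals the chosen endgame (three steps from 14 either way), and for the C–C bond formation it is the better plan. The chosen endgame keeps every carbon at its final oxidation level and needs no oxidant at the end. On ring A the two are identical.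

Key step: step 7

Assumption: the target is handled as the open-chain hydroxy diketone as drawn; a cyclic hemiketal between O7 and Cb, if it forms, is taken to equilibrate with it and to need no step of its own.

##### Route

Step 1
Reactants: 1 3,5-difluoroanisole
Product: 3 (2,6-difluoro-4-methoxyphenyl)trimethylsilane, via (2,6-difluoro-4-methoxyphenyl)lithium 2 (not isolated)
Conditions: n-BuLi, THF, −78 °C; then Me3SiCl, −78 °C to rt
Reagents that add atoms: chlorotrimethylsilane, C[Si](C)(C)Cl
Why: Directed ortho-lithiation; the hydrogen between the two fluorines is the most acidic on the ring, so n-BuLi removes it and Me3SiCl caps the site, which keeps this carbon (later C8) out of the next two metalations.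

Step 2
Reactants: 3 (2,6-difluoro-4-methoxyphenyl)trimethylsilane
Product: 5 (2,6-difluoro-3-iodo-4-methoxyphenyl)trimethylsilane, via [2,4-difluoro-6-methoxy-3-(trimethylsilyl)phenyl]lithium 4 (not isolated)
Conditions: s-BuLi, THF, −78 °C; then I2, THF, −78 °C to rt
Reagents that add atoms: iodine, [I][I]
Why: Second directed ortho-lithiation at one of the two equivalent C–H sites flanked by OMe and F (the only ring hydrogens left), followed by iodinolysis of the aryllithium; the mirror symmetry of 3 makes the choice of site irrelevant.

Step 3
Reactants: 5 (2,6-difluoro-3-iodo-4-methoxyphenyl)trimethylsilane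
Product: 7 methyl 4,6-difluoro-3-iodo-2-methoxy-5-(trimethylsilyl)benzoate, via [2,4-difluoro-5-iodo-6-methoxy-3-(trimethylsilyl)phenyl]lithium 6 (not isolated)
Conditions: LiN(iPr)2, THF, −78 °C; then cannulated into ClCO2Me (3 equiv), THF, −78 °C to rt
Reagents that add atoms: methyl chloroformate, COC(=O)Cl
Why: Directed ortho-metalation and electrophilic trapping; the last ring hydrogen, again between OMe and F, is removed by the amide base (an alkyllithium would exchange the iodine), and inverse addition to excess chloroformate should keep the aryllithium from adding to the ester just formed.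

Step 4
Reactants: 7 methyl 4,6-difluoro-3-iodo-2-methoxy-5-(trimethylsilyl)benzoate
Product: 8 methyl 4,6-difluoro-3-iodo-2-methoxybenzoate
Conditions: Bu4NF·3H2O, THF, 0 °C to rt
Reagents that add atoms: none
Why: Fluoride-induced protodesilylation; the aryl–Si bond flanked by two fluorines should cleave easily because both stabilise the developing aryl anion, which water protonates, while ester and iodide are untouched.

Step 5
Reactants: 8 methyl 4,6-difluoro-3-iodo-2-methoxybenzoate; 9 2-methylbut-3-yn-2-ol
Product: 10 methyl 4,6-difluoro-3-(3-hydroxy-3-methylbut-1-yn-1-yl)-2-methoxybenzoate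
Conditions: PdCl2(PPh3)2 (2 mol%), CuI (4 mol%), Et3N, THF, 45 °C
Reagents that add atoms: none
Why: Sonogashira coupling of an electron-poor aryl iodide with a terminal alkyne; the free tertiary alcohol is tolerated, the C–F bonds are inert to zerovalent palladium here, and a tertiary amine is used so that no amine can displace an activated fluoride.

Step 6
Reactants: 10 methyl 4,6-difluoro-3-(3-hydroxy-3-methylbut-1-yn-1-yl)-2-methoxybenzoate
Product: 11 methyl 4,6-difluoro-3-[(1Z)-3-hydroxy-3-methylbut-1-en-1-yl]-2-methoxybenzoate
Conditions: H2 (1 atm), 5% Pd on CaCO3 poisoned with Pb(OAc)2, quinoline, EtOAc, rt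
Reagents that add atoms: none
Why: Lindlar semihydrogenation; both hydrogens are delivered from the catalyst surface to the same face of the alkyne, so the Z alkene should result, and the poisoned surface with quinoline should stop the reduction at the alkene and leave the C–F bonds alone.

Step 7
Reactants: 11 methyl 4,6-difluoro-3-[(1Z)-3-hydroxy-3-methylbut-1-en-1-yl]-2-methoxybenzoate
Product: 14 methyl 7-fluoro-5-methoxy-2,2-dimethyl-2H-chromene-6-carboxylate, via potassium tertiary alkoxide 12 (not isolated), via Meisenheimer adduct 13 (not isolated)
Conditions: KN(SiMe3)2 (1.1 equiv), THF/DMF 5:1, 0.02 M, −20 °C to rt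
Reagents that add atoms: none
Why: The amide base deprotonates the tertiary alcohol to alkoxide 12, which adds to the fluorine-bearing carbon para to the ester (C8a) to give adduct 13, whose charge is taken up by the ester as an enolate and steadied inductively by the remaining fluorine; loss of fluoride restores the arene and gives 14. The closest known reaction type is the intramolecular SNAr etherification of fluoroarenes activated by a para carbonyl group, as used for chromans and benzofurans. One six-membered ring (O1, C2, C3, C4, C4a, C8a) is closed; counted on the C8a=C8 π bond it is formally a 6-exo-trig closure with the leaving fluoride outside the ring, and rotation about C4a–C4 lets the oxygen approach C8a from above the ring plane. No stereocentre is created, since the sp3 carbon of 13 is lost again with the fluoride. Site selectivity is needed between the two carbons the tether can reach, C8a (F) and C5 (OMe); the fluorine-bearing carbon is the more electrophilic, fluoride is the better nucleofuge in addition–elimination and this site is para to the ester, whereas the fluoride ortho to the ester cannot be reached at all. Selectivity for ring closure over intermolecular attack on that ortho fluoride or on the ester is secured by a base that is not itself a nucleophile, so that the tethered alkoxide is the only nucleophile present, and by high dilution. The Z geometry fixed in step 6 is what places the oxygen next to C8a.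

Step 8
Reactants: 15 4-hydroxybenzaldehyde
Product: 16 4-(1,3-dithian-2-yl)phenol
Conditions: HS(CH2)3SH, BF3·OEt2 (cat.), CH2Cl2, 0 °C to rt
Reagents that add atoms: propane-1,3-dithiol, SCCCS
Why: Lewis-acid-catalysed dithioacetalisation of an aldehyde; it is run before the prenylation so that BF3 and thiol never meet the acid-sensitive prenyl ether.

Step 9
Reactants: 16 4-(1,3-dithian-2-yl)phenol
Product: 17 2-{4-[(3-methylbut-2-en-1-yl)oxy]phenyl}-1,3-dithiane
Conditions: prenyl bromide, K2CO3, acetone, 50 °C
Reagents that add atoms: 1-bromo-3-methylbut-2-ene, CC(C)=CCBr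
Why: Williamson etherification (SN2 at the primary allylic bromide); the phenoxide is a far better nucleophile than the thioacetal sulfurs.

Step 10
Reactants: 17 2-{4-[(3-methylbut-2-en-1-yl)oxy]phenyl}-1,3-dithiane; 14 methyl 7-fluoro-5-methoxy-2,2-dimethyl-2H-chromene-6-carboxylate
Product: 19 (7-fluoro-5-methoxy-2,2-dimethyl-2H-chromen-6-yl)(2-{4-[(3-methylbut-2-en-1-yl)oxy]phenyl}-1,3-dithian-2-yl)methanone, via 2-lithio-1,3-dithiane 18 (not isolated)
Conditions: 17 (1.2 equiv), n-BuLi (1.15 equiv), THF, −78 to −30 °C; then 14, −78 to 0 °C
Reagents that add atoms: none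
Why: Corey–Seebach umpolung; n-BuLi removes the benzylic C2–H of the dithiane (much more acidic than the allylic OCH2) and carbanion 18 acylates the ester, whose carbonyl is easier to reach and more electrophilic with the small, electron-withdrawing fluorine at C7 than with an oxygen substituent there; the crowded ketone should not take up a second equivalent.

Step 11
Reactants: 19 (7-fluoro-5-methoxy-2,2-dimethyl-2H-chromen-6-yl)(2-{4-[(3-methylbut-2-en-1-yl)oxy]phenyl}-1,3-dithian-2-yl)methanone
Product: 21 (7-hydroxy-5-methoxy-2,2-dimethyl-2H-chromen-6-yl)(2-{4-[(3-methylbut-2-en-1-yl)oxy]phenyl}-1,3-dithian-2-yl)methanone, via 2-(methylsulfonyl)ethyl aryl ether 20 (not isolated)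
Conditions: MeSO2CH2CH2OH (2 equiv), NaH (4 equiv), DMF, 0 to 40 °C; then aq. NH4Cl
Reagents that add atoms: 2-(methylsulfonyl)ethanol, CS(=O)(=O)CCO
Why: SNAr hydroxylation with a hydroxide surrogate; the sulfonylethoxide displaces the fluoride ortho to the ketone to give ether 20, which loses methyl vinyl sulfone by base-induced β-elimination and leaves the phenoxide; the ketone has no enolisable hydrogen and the dithiane keeps Cb out of reach of the alkoxide.

Step 12
Reactants: 21 (7-hydroxy-5-methoxy-2,2-dimethyl-2H-chromen-6-yl)(2-{4-[(3-methylbut-2-en-1-yl)oxy]phenyl}-1,3-dithian-2-yl)methanone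
Product: 22 ficucaricone C, 1-(7-hydroxy-5-methoxy-2,2-dimethyl-2H-chromen-6-yl)-2-{4-[(3-methylbut-2-en-1-yl)oxy]phenyl}ethane-1,2-dione
Conditions: MeI (excess), CaCO3, MeCN/H2O 4:1, 50 °C
Reagents that add atoms: water, O
Why: Alkylative hydrolysis of a dithioketal; S-methylation turns sulfur into a leaving group, the cation at Cb is stabilised by the para-alkoxyphenyl ring, and water supplies the carbonyl oxygen, while the near-neutral CaCO3 buffer should spare the chromene alkene, the prenyl ether, the phenol and the new diketone.

##### Compound list

1 | 3,5-difluoroanisole | COc1cc(F)cc(F)c1 | starting material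
2 | (2,6-difluoro-4-methoxyphenyl)lithium | COc1cc(F)c([Li])c(F)c1 | intermediate
3 | (2,6-difluoro-4-methoxyphenyl)trimethylsilane | COc1cc(F)c([Si](C)(C)C)c(F)c1 | intermediate
4 | [2,4-difluoro-6-methoxy-3-(trimethylsilyl)phenyl]lithium | COc1cc(F)c([Si](C)(C)C)c(F)c1[Li] | intermediate
5 | (2,6-difluoro-3-iodo-4-methoxyphenyl)trimethylsilane | COc1cc(F)c([Si](C)(C)C)c(F)c1I | intermediate
6 | [2,4-difluoro-5-iodo-6-methoxy-3-(trimethylsilyl)phenyl]lithium | COc1c([Li])c(F)c([Si](C)(C)C)c(F)c1I | intermediate
7 | methyl 4,6-difluoro-3-iodo-2-methoxy-5-(trimethylsilyl)benzoate | COC(=O)c1c(F)c([Si](C)(C)C)c(F)c(I)c1OC | intermediate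
8 | methyl 4,6-difluoro-3-iodo-2-methoxybenzoate | COC(=O)c1c(F)cc(F)c(I)c1OC | intermediate
9 | 2-methylbut-3-yn-2-ol | CC(C)(O)C#C | starting material
10 | methyl 4,6-difluoro-3-(3-hydroxy-3-methylbut-1-yn-1-yl)-2-methoxybenzoate | COC(=O)c1c(F)cc(F)c(C#CC(C)(C)O)c1OC | intermediate
11 | methyl 4,6-difluoro-3-[(1Z)-3-hydroxy-3-methylbut-1-en-1-yl]-2-methoxybenzoate | COC(=O)c1c(F)cc(F)c(/C=C\C(C)(C)O)c1OC | intermediate
12 | potassium tertiary alkoxide of 11 (Z alkene retained) | COC(=O)c1c(F)cc(F)c(/C=C\C(C)(C)[O-])c1OC.[K+] | intermediate
13 | Meisenheimer adduct, potassium salt, racemic at the sp3 carbon C8a, drawn as the ester enolate | COC([O-])=C1C(F)=CC2(F)OC(C)(C)C=CC2=C1OC.[K+] | intermediate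
14 | methyl 7-fluoro-5-methoxy-2,2-dimethyl-2H-chromene-6-carboxylate | COC(=O)c1c(F)cc2OC(C)(C)C=Cc2c1OC | intermediate
15 | 4-hydroxybenzaldehyde | O=Cc1ccc(O)cc1 | starting material
16 | 4-(1,3-dithian-2-yl)phenol | Oc1ccc(cc1)C1SCCCS1 | intermediate
17 | 2-{4-[(3-methylbut-2-en-1-yl)oxy]phenyl}-1,3-dithiane | CC(C)=CCOc1ccc(cc1)C1SCCCS1 | intermediate
18 | (2-{4-[(3-methylbut-2-en-1-yl)oxy]phenyl}-1,3-dithian-2-yl)lithium | [Li]C1(SCCCS1)c1ccc(OCC=C(C)C)cc1 | intermediate
19 | (7-fluoro-5-methoxy-2,2-dimethyl-2H-chromen-6-yl)(2-{4-[(3-methylbut-2-en-1-yl)oxy]phenyl}-1,3-dithian-2-yl)methanone | COc1c2C=CC(C)(C)Oc2cc(F)c1C(=O)C1(SCCCS1)c1ccc(OCC=C(C)C)cc1 | intermediate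
20 | {5-methoxy-2,2-dimethyl-7-[2-(methylsulfonyl)ethoxy]-2H-chromen-6-yl}(2-{4-[(3-methylbut-2-en-1-yl)oxy]phenyl}-1,3-dithian-2-yl)methanone | COc1c2C=CC(C)(C)Oc2cc(OCCS(C)(=O)=O)c1C(=O)C1(SCCCS1)c1ccc(OCC=C(C)C)cc1 | intermediate
21 | (7-hydroxy-5-methoxy-2,2-dimethyl-2H-chromen-6-yl)(2-{4-[(3-methylbut-2-en-1-yl)oxy]phenyl}-1,3-dithian-2-yl)methanone | COc1c2C=CC(C)(C)Oc2cc(O)c1C(=O)C1(SCCCS1)c1ccc(OCC=C(C)C)cc1 | intermediate
22 | ficucaricone C, 1-(7-hydroxy-5-methoxy-2,2-dimethyl-2H-chromen-6-yl)-2-{4-[(3-methylbut-2-en-1-yl)oxy]phenyl}ethane-1,2-dione | COc1c2c(cc(O)c1C(=O)C(=O)c1ccc(OCC=C(C)C)cc1)OC(C)(C)C=C2 | target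

##### Step count and least certain steps

Total step count: 12 (steps 1 to 12). Longest linear sequence: 10 steps (1, 2, 3, 4, 5, 6, 7, 10, 11, 12) from 3,5-difluoroanisole; the ring B branch has 2 steps (8, 9).

**Step 7 (key step).** The most likely failure is slow ring closure, because the short, rigid Z-alkenyl tether may not let the alkoxide reach the out-of-plane approach that addition to the arene needs. Intermolecular substitution at the fluoride ortho to the ester (oligomerisation) or displacement of the C5 methoxy group could then compete. The fallback replaces the rigid tether by a flexible one and adds the alkene afterwards. It sets out from 10. Full hydrogenation (H2, 10% Pd/C, EtOAc) should give methyl 4,6-difluoro-3-(3-hydroxy-3-methylbutyl)-2-methoxybenzoate F1. The same SNAr closure (KN(SiMe3)2, THF/DMF) should then give the chroman, methyl 7-fluoro-5-methoxy-2,2-dimethyl-3,4-dihydro-2H-chromene-6-carboxylate F2. Benzylic dehydrogenation with DDQ (dioxane, reflux), helped by the two oxygen donors ortho to C4a, returns to the route at 14.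

**Step 10.** The tertiary carbanion 18 may fail to add to the shielded ester carbonyl, or may instead substitute the fluoride ortho to the ester, because both ortho positions crowd the carbonyl. The fallback lowers the electrophile to the aldehyde level, which is less hindered and much more reactive. It sets out from 14. Reduction with iBu2AlH (CH2Cl2, −78 to 0 °C) should give (7-fluoro-5-methoxy-2,2-dimethyl-2H-chromen-6-yl)methanol F3, and MnO2 (CH2Cl2) 7-fluoro-5-methoxy-2,2-dimethyl-2H-chromene-6-carbaldehyde F4. Addition of 18 (THF, −78 °C) should give the racemic carbinol (7-fluoro-5-methoxy-2,2-dimethyl-2H-chromen-6-yl)(2-{4-[(3-methylbut-2-en-1-yl)oxy]phenyl}-1,3-dithian-2-yl)methanol F5. Swern oxidation ((COCl)2, DMSO, Et3N), which leaves dithianes alone, returns to the route at 19.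

**Step 11.** The substitution may be too slow, because the ketone is twisted out of conjugation by its two ortho neighbours and its quaternary α-carbon and so activates C7 mainly inductively. Prolonged heating would then favour decay of the alkoxide reagent and attack at the ketone. The fallback moves the C7–O bond formation back to the ester, which is the more dependable activator, and carries the oxygen through as a fluoride-labile ether. It sets out from 14.
- SNAr with 2-(trimethylsilyl)ethanol and NaH (THF/DMF) should give methyl 5-methoxy-2,2-dimethyl-7-[2-(trimethylsilyl)ethoxy]-2H-chromene-6-carboxylate F6. Any ester exchange here is harmless because the ester is reduced next.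
- iBu2AlH should give {5-methoxy-2,2-dimethyl-7-[2-(trimethylsilyl)ethoxy]-2H-chromen-6-yl}methanol F7, and MnO2 the aldehyde 5-methoxy-2,2-dimethyl-7-[2-(trimethylsilyl)ethoxy]-2H-chromene-6-carbaldehyde F8.
- Addition of 18 should give the racemic carbinol F9, and Swern oxidation the ketone F10.
- Bu4NF (DMF, 50 °C) should cleave the silylethyl ether with loss of ethene and return to the route at 21.

**Step 12.** The thioketal may resist alkylative opening, because the adjacent ketone destabilises the cation at Cb and the quaternary centre is crowded. Forcing the reaction would expose the phenol to methylation. The fallback masks the phenol and switches to an oxidative unmasking with a trivalent iodine reagent. It sets out from 21. Acetylation (Ac2O, pyridine, DMAP cat.) should give the aryl acetate F11. PhI(OCOCF3)2 in MeCN/H2O at 0 °C should then open the dithiane to the acetoxy diketone F12. Brief methanolysis (K2CO3, MeOH, 0 °C) returns to the route at 22.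

**Step 3.** Iodine–lithium exchange between aryllithium 6 and not yet metalated 5 could scramble the iodine, or 6 could add to the ester just formed. Both would arise because a metalated iodoarene and an acylating agent share the flask. The fallback reverses the order of the two electrophiles and carries the carboxyl group as its lithium salt. It sets out from 3. Lithiation (s-BuLi, THF, −78 °C) and quenching with CO2 should give 2,4-difluoro-6-methoxy-3-(trimethylsilyl)benzoic acid F13. Metalation of its lithium salt at the last ring hydrogen with lithium 2,2,6,6-tetramethylpiperidide (2.2 equiv, THF, −78 °C) and iodination should give 4,6-difluoro-3-iodo-2-methoxy-5-(trimethylsilyl)benzoic acid F14. Esterification (MeI, K2CO3, DMF) returns to the route at 7.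

##### Further compounds

F1 | step 7 | methyl 4,6-difluoro-3-(3-hydroxy-3-methylbutyl)-2-methoxybenzoate | COC(=O)c1c(F)cc(F)c(CCC(C)(C)O)c1OC
F2 | step 7 | methyl 7-fluoro-5-methoxy-2,2-dimethyl-3,4-dihydro-2H-chromene-6-carboxylate | COC(=O)c1c(F)cc2OC(C)(C)CCc2c1OC
F3 | step 10 | (7-fluoro-5-methoxy-2,2-dimethyl-2H-chromen-6-yl)methanol | COc1c2C=CC(C)(C)Oc2cc(F)c1CO
F4 | step 10 | 7-fluoro-5-methoxy-2,2-dimethyl-2H-chromene-6-carbaldehyde | COc1c2C=CC(C)(C)Oc2cc(F)c1C=O
F5 | step 10 | racemic (7-fluoro-5-methoxy-2,2-dimethyl-2H-chromen-6-yl)(2-{4-[(3-methylbut-2-en-1-yl)oxy]phenyl}-1,3-dithian-2-yl)methanol | COc1c2C=CC(C)(C)Oc2cc(F)c1C(O)C1(SCCCS1)c1ccc(OCC=C(C)C)cc1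
F6 | step 11 | methyl 5-methoxy-2,2-dimethyl-7-[2-(trimethylsilyl)ethoxy]-2H-chromene-6-carboxylate | COC(=O)c1c(OCC[Si](C)(C)C)cc2OC(C)(C)C=Cc2c1OC
F7 | step 11 | {5-methoxy-2,2-dimethyl-7-[2-(trimethylsilyl)ethoxy]-2H-chromen-6-yl}methanol | COc1c2C=CC(C)(C)Oc2cc(OCC[Si](C)(C)C)c1CO
F8 | step 11 | 5-methoxy-2,2-dimethyl-7-[2-(trimethylsilyl)ethoxy]-2H-chromene-6-carbaldehyde | COc1c2C=CC(C)(C)Oc2cc(OCC[Si](C)(C)C)c1C=O
F9 | step 11 | racemic {5-methoxy-2,2-dimethyl-7-[2-(trimethylsilyl)ethoxy]-2H-chromen-6-yl}(2-{4-[(3-methylbut-2-en-1-yl)oxy]phenyl}-1,3-dithian-2-yl)methanol | COc1c2C=CC(C)(C)Oc2cc(OCC[Si](C)(C)C)c1C(O)C1(SCCCS1)c1ccc(OCC=C(C)C)cc1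
F10 | step 11 | {5-methoxy-2,2-dimethyl-7-[2-(trimethylsilyl)ethoxy]-2H-chromen-6-yl}(2-{4-[(3-methylbut-2-en-1-yl)oxy]phenyl}-1,3-dithian-2-yl)methanone | COc1c2C=CC(C)(C)Oc2cc(OCC[Si](C)(C)C)c1C(=O)C1(SCCCS1)c1ccc(OCC=C(C)C)cc1
F11 | step 12 | 5-methoxy-2,2-dimethyl-6-[(2-{4-[(3-methylbut-2-en-1-yl)oxy]phenyl}-1,3-dithian-2-yl)carbonyl]-2H-chromen-7-yl acetate | COc1c2C=CC(C)(C)Oc2cc(OC(C)=O)c1C(=O)C1(SCCCS1)c1ccc(OCC=C(C)C)cc1
F12 | step 12 | 5-methoxy-2,2-dimethyl-6-(2-{4-[(3-methylbut-2-en-1-yl)oxy]phenyl}-2-oxoacetyl)-2H-chromen-7-yl acetate | COc1c2C=CC(C)(C)Oc2cc(OC(C)=O)c1C(=O)C(=O)c1ccc(OCC=C(C)C)cc1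
F13 | step 3 | 2,4-difluoro-6-methoxy-3-(trimethylsilyl)benzoic acid | COc1cc(F)c([Si](C)(C)C)c(F)c1C(O)=O
F14 | step 3 | 4,6-difluoro-3-iodo-2-methoxy-5-(trimethylsilyl)benzoic acid | COc1c(I)c(F)c([Si](C)(C)C)c(F)c1C(O)=O
A1 | alternative 1 | mono-imine of the target diketone at Cb, N-(2,4,4-trimethylpentan-2-yl), imine geometry not defined | COc1c2C=CC(C)(C)Oc2cc(O)c1C(=O)C(=NC(C)(C)CC(C)(C)C)c1ccc(OCC=C(C)C)cc1
A2 | alternative 1 | benzodioxinone (acetone acetal) of 7-hydroxy-5-methoxy-2,2-dimethyl-2H-chromene-6-carboxylic acid | COc1c2C=CC(C)(C)Oc2cc2OC(C)(C)OC(=O)c12
A3 | alternative 1 | 2-isocyano-2,4,4-trimethylpentane | [C-]#[N+]C(C)(C)CC(C)(C)C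
A4 | alternative 1 | {4-[(3-methylbut-2-en-1-yl)oxy]phenyl}lithium | [Li]c1ccc(OCC=C(C)C)cc1
A5 | alternative 1 | lithiated imine from A4 and A3, imine geometry not defined | [Li]C(=NC(C)(C)CC(C)(C)C)c1ccc(OCC=C(C)C)cc1
A6 | alternative 2 | 1-[4,6-dihydroxy-2-methoxy-3-(3-methylbut-2-en-1-yl)phenyl]-2,2-dimethoxy-2-{4-[(3-methylbut-2-en-1-yl)oxy]phenyl}ethanone | COc1c(CC=C(C)C)c(O)cc(O)c1C(=O)C(OC)(OC)c1ccc(OCC=C(C)C)cc1
A7 | alternative 2 | 1-methoxy-7-methyl-1,3-bis(trimethylsilyloxy)octa-1,3,6-triene, mixture of alkene isomers | COC(O[Si](C)(C)C)=CC(O[Si](C)(C)C)=CCC=C(C)C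
A8 | alternative 2 | 1,1,4-trimethoxy-1-{4-[(3-methylbut-2-en-1-yl)oxy]phenyl}but-3-yn-2-one | COC#CC(=O)C(OC)(OC)c1ccc(OCC=C(C)C)cc1
A9 | alternative 3 | racemic 2-{4-[(3-methylbut-2-en-1-yl)oxy]phenyl}benzofuran-3(2H)-one fused to the 5-methoxy-2,2-dimethylchromene | COc1c2C(=O)C(c3ccc(OCC=C(C)C)cc3)Oc2cc2OC(C)(C)C=Cc12
A10 | alternative 3 | methyl 5-methoxy-2,2-dimethyl-7-({4-[(3-methylbut-2-en-1-yl)oxy]phenyl}methoxy)-2H-chromene-6-carboxylate | COC(=O)c1c(OCc2ccc(OCC=C(C)C)cc2)cc2OC(C)(C)C=Cc2c1OC
A11 | alternative 3 | {4-[(3-methylbut-2-en-1-yl)oxy]phenyl}methanol | OCc1ccc(OCC=C(C)C)cc1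
A12 | alternative 3 | racemic 2-hydroxy-2-{4-[(3-methylbut-2-en-1-yl)oxy]phenyl}benzofuran-3(2H)-one fused to the 5-methoxy-2,2-dimethylchromene, ring tautomer of 22 | COc1c2C(=O)C(O)(c3ccc(OCC=C(C)C)cc3)Oc2cc2OC(C)(C)C=Cc12
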